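**Plan**
Locants: ring A has the ether O on C1, OMe on C2, Br on C3 and C5; ring B has the ether O on C1', OH on C2', Br on C3' and C5', OMe on C6'.
Retrosynthesis: cut the two ring B C–Br bonds and the ring A O–CH3 bond, then the ring A C2–O bond (carried as C2–B), then the C1–O(ether) and C2–B bonds together.
Enabling feature: ring A carries the ether oxygen on C1, a second oxygen on the neighbouring C2 and a bromine on C3. A 3-bromoaryne gives exactly this flanked vicinal pair, with fixed orientation, when an O–B bond adds across its triple bond.
Forward: ring A enters as an ortho-silylaryl triflate made from 2,4,6-tribromophenol, and ring B as the pinacol borate of a 2,6-dioxygenated phenol made from 3-methoxyphenol. No ring is formed; the arenes are joined in step 6, followed by C–B oxidation, O-methylation, MOM cleavage and double bromination of ring B.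
Stereochemistry: the target has no stereocentre, so none has to be set.

Key step: step 6

**Step 1**
Reactants: 1 2,4,6-tribromophenol
Product: 2 trimethyl(2,4,6-tribromophenoxy)silane
Conditions: HMDS, THF, 70 °C; volatiles removed
Reagents that add atoms: hexamethyldisilazane, C[Si](C)(C)N[Si](C)(C)C
Why: Silylation of the acidic phenol by HMDS is driven by loss of ammonia and gives the aryl silyl ether needed for the later oxygen-to-carbon silyl shift.

**Step 2**
Reactants: 2 trimethyl(2,4,6-tribromophenoxy)silane
Product: 5 2,4-dibromo-6-(trimethylsilyl)phenyl trifluoromethanesulfonate, via aryllithium 3 (not isolated), via lithium phenoxide 4 (not isolated)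
Conditions: n-BuLi, THF, −100 to −78 °C; then Tf2O, −78 to 0 °C
Reagents that add atoms: trifluoromethanesulfonic anhydride, O=S(=O)(OS(=O)(=O)C(F)(F)F)C(F)(F)F
Why: Bromine–lithium exchange at a bromine ortho to oxygen gives aryllithium 3, whose irreversible 1,3 oxygen-to-carbon silyl migration (retro-Brook rearrangement) draws the exchange equilibrium to the ortho position and leaves lithium phenoxide 4 for triflation, the standard entry to ortho-silylaryl triflates from ortho-bromophenols.

**Step 3**
Reactants: 6 3-methoxyphenol
Product: 7 1-methoxy-3-(methoxymethoxy)benzene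
Conditions: NaH, MOMCl, THF/DMF, 0 °C to rt
Reagents that add atoms: chloromethyl methyl ether, COCCl
Why: Williamson-type alkylation of the sodium phenoxide installs an acetal that acts as ortho-director in step 4 and masks the ring B hydroxyl until step 9.

**Step 4**
Reactants: 7 1-methoxy-3-(methoxymethoxy)benzene
Product: 10 2-methoxy-6-(methoxymethoxy)phenol, via aryllithium 8 (not isolated), via lithium aryltrimethoxyborate 9 (not isolated)
Conditions: n-BuLi, THF, 0 °C to rt; B(OMe)3, −78 °C to rt; then H2O2 (30% aq.), AcOH, 0 °C to rt
Reagents that add atoms: hydrogen peroxide, OO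
Why: Directed ortho-metalation occurs at the carbon between the two cooperating oxygen directors, and borylation of aryllithium 8 followed by peroxide oxidation of borate 9 (aryl shift from boron to oxygen) turns the C–Li bond into the phenol C–O bond.

**Step 5**
Reactants: 10 2-methoxy-6-(methoxymethoxy)phenol; 11 pinacolborane (4,4,5,5-tetramethyl-1,3,2-dioxaborolane)
Product: 12 2-[2-methoxy-6-(methoxymethoxy)phenoxy]-4,4,5,5-tetramethyl-1,3,2-dioxaborolane
Conditions: toluene, 60 °C, argon sweep (H2 vented); evaporated and used directly under argon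
Reagents that add atoms: none
Why: Dehydrogenative coupling of the phenol O–H with the B–H bond forms the aryl borate with hydrogen as the only by-product, so the moisture-sensitive ester needs no purification.

**Step 6**
Reactants: 5 2,4-dibromo-6-(trimethylsilyl)phenyl trifluoromethanesulfonate; 12 2-[2-methoxy-6-(methoxymethoxy)phenoxy]-4,4,5,5-tetramethyl-1,3,2-dioxaborolane (2 equiv)
Product: 16 2-{2,4-dibromo-6-[2-methoxy-6-(methoxymethoxy)phenoxy]phenyl}-4,4,5,5-tetramethyl-1,3,2-dioxaborolane, via 3,5-dibromobenzyne 13 (not isolated), via potassium phenoxide 14 (not isolated), via aryl potassium 15 (not isolated)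
Conditions: KF (1.2 equiv), 18-crown-6 (0.2 equiv), THF, 0 °C to rt; aq. NH4Cl work-up
Reagents that add atoms: none
Why: Proposed new method: fluoride cleaves the C–Si bond of 5 and triflate departs to release aryne 13, while a little fluoride opening the B–O bond of 12 supplies potassium phenoxide 14 as chain carrier. Phenoxide 14 adds through oxygen to C1 of 13 and the resulting aryl potassium 15 is trapped at C2 by the electrophilic boron of a further molecule of 12, which returns 14, so the net event is insertion of the aryne into the O–B bond with formation of the C1–O and C2–B bonds. The closest known reaction types are the fluoride-induced O-arylation of phenols with ortho-silylaryl triflates, the insertion of arynes into N–Si and S–Sn sigma bonds and the oxyboration of alkynes. No ring is closed and no stereocentre is created. The step needs regioselectivity, secured by the C3 bromine, which distorts the aryne so that C1 is the more electrophilic terminus and stabilises the developing charge at C2 inductively, an effect expected to outweigh the weak opposite bias of the remote C5 bromine. It also needs boron capture by 15 to outpace bromide loss and protonation, for which 12 is used in excess in an aprotic ether with only a low concentration of dissolved fluoride.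

**Step 7**
Reactants: 16 2-{2,4-dibromo-6-[2-methoxy-6-(methoxymethoxy)phenoxy]phenyl}-4,4,5,5-tetramethyl-1,3,2-dioxaborolane
Product: 17 2,4-dibromo-6-[2-methoxy-6-(methoxymethoxy)phenoxy]phenol
Conditions: H2O2 (30% aq.), NaOH (1 M aq.), THF, 0 °C; then aq. NH4Cl
Reagents that add atoms: hydrogen peroxide, OO
Why: Hydroperoxide adds to boron and the aryl group migrates from boron to oxygen at the same carbon, the standard oxidation of an arylboronic ester to a phenol, which at 0 °C should be faster than protodeboronation.

**Step 8**
Reactants: 17 2,4-dibromo-6-[2-methoxy-6-(methoxymethoxy)phenoxy]phenol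
Product: 18 1,5-dibromo-2-methoxy-3-[2-methoxy-6-(methoxymethoxy)phenoxy]benzene
Conditions: MeI, K2CO3, DMF, rt
Reagents that add atoms: iodomethane, CI
Why: Williamson methylation of the acidic, bromine-flanked phenoxide forms the ring A methyl ether.

**Step 9**
Reactants: 18 1,5-dibromo-2-methoxy-3-[2-methoxy-6-(methoxymethoxy)phenoxy]benzene
Product: 19 2-(3,5-dibromo-2-methoxyphenoxy)-3-methoxyphenol
Conditions: HCl (2 M in MeOH), THF, 40 °C
Reagents that add atoms: none
Why: Acid-catalysed acetal exchange with methanol removes the MOM group, while the aryl methyl ethers, the diaryl ether and the aryl bromides are inert.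

**Step 10**
Reactants: 19 2-(3,5-dibromo-2-methoxyphenoxy)-3-methoxyphenol
Product: 20 4,6-dibromo-2-(3,5-dibromo-2-methoxyphenoxy)-3-methoxyphenol
Conditions: NBS (2.05 equiv), MeCN, 0 °C to rt
Reagents that add atoms: N-bromosuccinimide, O=C1CCC(=O)N1Br
Why: Electrophilic aromatic bromination is directed by the free ring B hydroxyl to its ortho and para positions C3' and C5', each also activated by the C6' methoxy group, whereas C4' is meta to both donors and ring A is deactivated by two bromines.

**Compound list**
1 | 2,4,6-tribromophenol | Oc1c(Br)cc(Br)cc1Br | starting material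
2 | trimethyl(2,4,6-tribromophenoxy)silane | C[Si](C)(C)Oc1c(Br)cc(Br)cc1Br | intermediate
3 | (3,5-dibromo-2-trimethylsilyloxyphenyl)lithium | [Li]c1cc(Br)cc(Br)c1O[Si](C)(C)C | intermediate
4 | lithium 2,4-dibromo-6-(trimethylsilyl)phenoxide | [Li+].[O-]c1c(Br)cc(Br)cc1[Si](C)(C)C | intermediate
5 | 2,4-dibromo-6-(trimethylsilyl)phenyl trifluoromethanesulfonate | C[Si](C)(C)c1cc(Br)cc(Br)c1OS(=O)(=O)C(F)(F)F | intermediate
6 | 3-methoxyphenol | COc1cccc(O)c1 | starting material
7 | 1-methoxy-3-(methoxymethoxy)benzene | COCOc1cccc(OC)c1 | intermediate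
8 | [2-methoxy-6-(methoxymethoxy)phenyl]lithium | [Li]c1c(OC)cccc1OCOC | intermediate
9 | lithium trimethoxy[2-methoxy-6-(methoxymethoxy)phenyl]borate | [Li+].CO[B-](OC)(OC)c1c(OC)cccc1OCOC | intermediate
10 | 2-methoxy-6-(methoxymethoxy)phenol | COCOc1cccc(OC)c1O | intermediate
11 | pinacolborane (4,4,5,5-tetramethyl-1,3,2-dioxaborolane) | CC1(C)OBOC1(C)C | starting material
12 | 2-[2-methoxy-6-(methoxymethoxy)phenoxy]-4,4,5,5-tetramethyl-1,3,2-dioxaborolane | COCOc1cccc(OC)c1OB1OC(C)(C)C(C)(C)O1 | intermediate
13 | 3,5-dibromobenzyne (3,5-dibromo-1,2-didehydrobenzene) | BrC1=CC(Br)=CC#C1 | intermediate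
14 | potassium 2-methoxy-6-(methoxymethoxy)phenoxide | [K+].COCOc1cccc(OC)c1[O-] | intermediate
15 | {2,4-dibromo-6-[2-methoxy-6-(methoxymethoxy)phenoxy]phenyl}potassium | [K]c1c(Br)cc(Br)cc1Oc1c(OC)cccc1OCOC | intermediate
16 | 2-{2,4-dibromo-6-[2-methoxy-6-(methoxymethoxy)phenoxy]phenyl}-4,4,5,5-tetramethyl-1,3,2-dioxaborolane | CC1(C)OB(OC1(C)C)c1c(Br)cc(Br)cc1Oc1c(OC)cccc1OCOC | intermediate
17 | 2,4-dibromo-6-[2-methoxy-6-(methoxymethoxy)phenoxy]phenol | Oc1c(Br)cc(Br)cc1Oc1c(OC)cccc1OCOC | intermediate
18 | 1,5-dibromo-2-methoxy-3-[2-methoxy-6-(methoxymethoxy)phenoxy]benzene | COc1c(Br)cc(Br)cc1Oc1c(OC)cccc1OCOC | intermediate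
19 | 2-(3,5-dibromo-2-methoxyphenoxy)-3-methoxyphenol | COc1c(Br)cc(Br)cc1Oc1c(OC)cccc1O | intermediate
20 | 4,6-dibromo-2-(3,5-dibromo-2-methoxyphenoxy)-3-methoxyphenol | COc1c(Br)cc(Br)cc1Oc1c(O)c(Br)cc(Br)c1OC | target

**Count**
Total steps: 10. Longest linear sequence: 8 steps (from 6 through steps 3, 4, 5, 6, 7, 8, 9 and 10 to 20). The branch from 1 contributes steps 1 and 2.

**Steps most likely to fail**

Step 6. Aryl potassium 15 may lose bromide to form a second aryne, or pick up a proton, before it reaches boron. Aryne release may also stall if fluoride is held on boron. The fallback uses known reactions only; it sets out from phenol 10 and returns at phenol 17. Phenol 10 and commercial 2,4-dibromo-6-fluorobenzaldehyde (O=Cc1c(F)cc(Br)cc1Br), with K2CO3 in DMF at 80 °C, should undergo nucleophilic aromatic substitution of the fluoride activated by the ortho formyl group. This should give 2,4-dibromo-6-[2-methoxy-6-(methoxymethoxy)phenoxy]benzaldehyde F1. Baeyer–Villiger oxidation with mCPBA in NaHCO3-buffered CH2Cl2 should then give 2,4-dibromo-6-[2-methoxy-6-(methoxymethoxy)phenoxy]phenyl formate F2. Catalytic K2CO3 in MeOH should cleave the formate to 17, after which steps 8 to 10 follow unchanged.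

Step 2. Exchange at the para bromine may compete with exchange at the ortho bromine, and the silyl group may be transferred between molecules instead of shifting to the ortho carbon. The fallback sets out from 1 and returns at 5. NaH and MOMCl should convert 1 into 1,3,5-tribromo-2-(methoxymethoxy)benzene F3. n-BuLi in Et2O at −78 °C, guided by chelation to the acetal oxygens, should exchange an ortho bromine to give [3,5-dibromo-2-(methoxymethoxy)phenyl]lithium F4. Quenching with Me3SiCl should give [3,5-dibromo-2-(methoxymethoxy)phenyl]trimethylsilane F5. HCl in MeOH at room temperature should free 2,4-dibromo-6-(trimethylsilyl)phenol F6. Deprotonation with n-BuLi to lithium phenoxide 4, followed by Tf2O, should then give 5.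

Step 10. The electron-rich free phenol may be over-brominated or oxidised, or a bromine may enter at C4'. The fallback sets out from 18 and returns at 20. NBS (2 equiv) in DMF should brominate ring B of the bis-ether 18 at C3' and C5', each ortho to one alkoxy group and para to the other. This should give 1,5-dibromo-3-[3,5-dibromo-2-methoxy-6-(methoxymethoxy)phenoxy]-2-methoxybenzene F7. HCl in MeOH should then remove the MOM group to give 20.

**Further compounds**
F1 | step 6 | 2,4-dibromo-6-[2-methoxy-6-(methoxymethoxy)phenoxy]benzaldehyde | O=Cc1c(Br)cc(Br)cc1Oc1c(OC)cccc1OCOC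
F2 | step 6 | 2,4-dibromo-6-[2-methoxy-6-(methoxymethoxy)phenoxy]phenyl formate | O=COc1c(Br)cc(Br)cc1Oc1c(OC)cccc1OCOC
F3 | step 2 | 1,3,5-tribromo-2-(methoxymethoxy)benzene | COCOc1c(Br)cc(Br)cc1Br
F4 | step 2 | [3,5-dibromo-2-(methoxymethoxy)phenyl]lithium | [Li]c1cc(Br)cc(Br)c1OCOC
F5 | step 2 | [3,5-dibromo-2-(methoxymethoxy)phenyl]trimethylsilane | COCOc1c(Br)cc(Br)cc1[Si](C)(C)C
F6 | step 2 | 2,4-dibromo-6-(trimethylsilyl)phenol | Oc1c(Br)cc(Br)cc1[Si](C)(C)C
F7 | step 10 | 1,5-dibromo-3-[3,5-dibromo-2-methoxy-6-(methoxymethoxy)phenoxy]-2-methoxybenzene | COc1c(Br)cc(Br)cc1Oc1c(OCOC)c(Br)cc(Br)c1OC
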